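## Retrosynthetic overview

1. The two hydroxyl groups go on last, by C–O bond formation on the finished carbon cage: Mukaiyama hydration of a C10 exocyclic methylene, preceded by conjugate borylation–oxidation of the bicyclo[2.2.2]octene lactone (C7′–OH, C7a′–H).
2. Rings C, D and E (cyclopentane and bicyclo[2.2.2]octane) come from one intramolecular Diels–Alder reaction of an ortho-dienone. The dienone is made by dearomatising C-alkylation of a C7-bromo-blocked 5-hydroxy-4,6-dimethylphthalide (ring F) with an allylic bromide.
3. The allylic bromide (rings A and B) comes from a spiro δ-lactone ketone by α-methylenation and allylic bromination with transposition.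
4. Key step: ring A is closed by a C–O-initiated (3+3) annulation of (R)-pulegone with propiolic acid (tertiary C–O bond, then 6-endo-dig C–C closure). The pulegone methyl stereocentre sets the spiro carbon and is erased later.
5. Ring order: B (chiral pool) → A → F (separate branch, C–H lactonisation) → C, D and E together.

Labels used below: terpenoid part C1–C12 (C3 δ-lactone carbonyl, C4 CMe2O, C5 spiro carbon, C8 and C9 ring-fusion carbons, C10 carbinol carbon, C11 and C12 the two CH2 links); phthalide part C1′–C7a′ (C1′ γ-lactone carbonyl, C3′ OCH2, C4′ and C6′ methyl-bearing quaternary carbons, C5′ ketone, C7′ carbinol carbon). The SMILES in the compound list define every configuration.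

## Route

Step 1
Reactants: 1 (R)-(+)-pulegone; 2 propiolic acid
Product: 4 (6R,9R)-1,1,9-trimethyl-2-oxaspiro[5.5]undec-4-ene-3,7-dione, via tertiary propiolate ester 3 (not isolated)
Conditions: Ph3PAuNTf2 (5 mol %), HNTf2 (5 mol %), 2 added slowly, ClCH2CH2Cl, 60 °C
Reagents that add atoms: none
Why: Proposed new method: a relay (3+3) spiro-annulation in which the strong acid and cationic monovalent gold first add the carboxylic O–H across the isopropylidene C=C (reversible conjugate, Markovnikov hydro-acyloxylation giving tertiary ester 3) and the gold-activated ynoate is then captured irreversibly by the ketone enol in a 6-endo-dig Conia-ene closure that fixes the cis ring-A alkene; the new C–C bond forms axially on the chair with the ring methyl and the CMe2O carbon equatorial, so the spiro carbon is set from the pulegone stereocentre; the closest known reaction types are acid- or gold-catalysed hydro-acyloxylation of alkenes, the gold-catalysed Conia-ene reaction and the 6-endo-dig cyclisation of aryl propiolates to coumarins.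

Step 2
Reactants: 4 (6R,9R)-1,1,9-trimethyl-2-oxaspiro[5.5]undec-4-ene-3,7-dione
Product: 5 (6R,9R)-1,1,9-trimethyl-8-methylidene-2-oxaspiro[5.5]undec-4-ene-3,7-dione
Conditions: (CH2O)n, PhNHMe·CF3CO2H, THF, 65 °C
Reagents that add atoms: paraformaldehyde (formaldehyde unit), C=O
Why: Mannich-type α-methylenation at C8, the only enolisable α-carbon because C6 is quaternary and the lactone has no α-hydrogen; no stereocentre is formed.

Step 3
Reactants: 5 (6R,9R)-1,1,9-trimethyl-8-methylidene-2-oxaspiro[5.5]undec-4-ene-3,7-dione
Product: 6 (6R)-8-(bromomethyl)-1,1,9-trimethyl-2-oxaspiro[5.5]undeca-4,8-diene-3,7-dione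
Conditions: NBS, AIBN (cat.), PhCF3, 80 °C
Reagents that add atoms: N-bromosuccinimide, O=C1CCC(=O)N1Br
Why: Wohl–Ziegler allylic bromination in which abstraction of the tertiary allylic C9–H gives a delocalised radical that is brominated at its primary terminus, giving the conjugated tetrasubstituted enone and erasing the now redundant C9 stereocentre.

Step 4
Reactants: 7 4-hydroxy-3,5-dimethylbenzoic acid
Product: 8 5-hydroxy-4,6-dimethyl-2-benzofuran-1(3H)-one
Conditions: Pd(OAc)2 (10 mol %), K2HPO4 (3 equiv), CH2Br2 (solvent), 140 °C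
Reagents that add atoms: dibromomethane, BrCBr
Why: Carboxylate-directed ortho C–H alkylation by CH2Br2 followed by intramolecular SN2 lactonisation (C–O bond) builds the phthalide; the two ortho positions are equivalent and the hindered phenol is only weakly deprotonated by the phosphate.

Step 5
Reactants: 8 5-hydroxy-4,6-dimethyl-2-benzofuran-1(3H)-one
Product: 9 7-bromo-5-hydroxy-4,6-dimethyl-2-benzofuran-1(3H)-one
Conditions: Br2, AcOH, 40 °C, dark
Reagents that add atoms: bromine, BrBr
Why: Electrophilic aromatic bromination at the only free ring position, which is ortho and para to the two methyl groups; the bromine blocks the C6 side for step 6 and is removed in step 7.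

Step 6
Reactants: 9 7-bromo-5-hydroxy-4,6-dimethyl-2-benzofuran-1(3H)-one; 6 (6R)-8-(bromomethyl)-1,1,9-trimethyl-2-oxaspiro[5.5]undeca-4,8-diene-3,7-dione
Product: 13 cage bromo-enoate diketone (7′-bromo-10-oxo-7′-ene precursor of 18), via sodium phenoxide 10 (not isolated), via ortho-dienone 11 (not isolated), via deconjugated trienone 12 (not isolated)
Conditions: NaH, toluene, 0 → 25 °C; then DBU (20 mol %), 95 °C
Reagents that add atoms: none
Why: Alkylative dearomatisation (C-alkylation of the 2,6-dimethylphenoxide by the allylic bromide in a non-polar medium, steered to C4 because bromine deactivates and shields the C6 side) gives both C4′ epimers of 11 in about equal amounts, DBU equilibrates the enone with its exo-methylene isomer 12, and the intramolecular Diels–Alder reaction of the epimer drawn forms C8–C3a′ and C12–C6′ with C8, C3a′ and C6′ dictated by C4′ through the three-atom tether and C9 ending cis-fused (it stays epimerisable α to the ketone); the diastereomeric cage from the other C4′ epimer is removed by chromatography.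

Step 7
Reactants: 13 cage bromo-enoate diketone
Product: 14 cage enoate diketone (10-oxo-7′-ene precursor of 18)
Conditions: Zn, AcOH, THF, 25 °C
Reagents that add atoms: none
Why: Reductive dehalogenation of the β-bromo-α,β-unsaturated lactone (a vinylogous acyl bromide) by zinc, which leaves the ketones, both lactone alkenes and all stereocentres untouched.

Step 8
Reactants: 14 cage enoate diketone
Product: 15 cage diene lactone (C10 exocyclic methylene, C7′=C7a′)
Conditions: Zn, CH2Br2, TiCl4, THF, 0 → 25 °C
Reagents that add atoms: dibromomethane, BrCBr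
Why: Takai–Lombardo methylenation, non-basic and selective for the C10 ketone over the lactones and over the C5′ ketone, which is flanked by two quaternary carbons; C9 is no longer epimerisable afterwards.

Step 9
Reactants: 15 cage diene lactone
Product: 17 7′-hydroxy cage lactone with C10 exocyclic methylene, via C7′ pinacol boronate 16 (not isolated)
Conditions: B2pin2, CuCl (10 mol %), NaOtBu (15 mol %), Xantphos (10 mol %), MeOH (2 equiv), THF, 25 °C; then NaBO3·4H2O, THF/H2O, 25 °C
Reagents that add atoms: bis(pinacolato)diboron, CC1(C)OB(OC1(C)C)B1OC(C)(C)C(C)(C)O1 (boryl group of 16); sodium perborate, [Na+].[Na+].O[B-]1(O)OO[B-](O)(O)OO1 (oxygen of 17)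
Why: Copper-catalysed conjugate borylation then oxidation with retention (a net anti hydration, forming the C7′–O bond): the strained, s-cis-locked alkylidene γ-lactone reacts in preference to the ring-A lactone whose β-carbon is neopentylic, boron adds to C7′ from the face syn to the C5′ ketone bridge, and C7a′ is protonated from the opposite face, which is also the expected thermodynamic configuration of this epimerisable centre.

Step 10
Reactants: 17 7′-hydroxy cage lactone with C10 exocyclic methylene
Product: 18 CNP0360620.2 (target)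
Conditions: Co(acac)2 (20 mol %), PhSiH3, O2 (1 atm), THF, 0 → 25 °C
Reagents that add atoms: dioxygen, O=O
Why: Mukaiyama hydration (cobalt hydride hydrogen-atom transfer, Markovnikov) in which the tertiary C10 radical is trapped by O2 on the face away from the syn-axial C12 methylene bridge, giving the hydroxyl cis to C11, while Co(acac)2 is expected to leave the electron-poor ring-A alkene alone.

## Compound list

1 | (R)-(+)-pulegone, (5R)-5-methyl-2-(propan-2-ylidene)cyclohexan-1-one | C[C@@H]1CCC(=C(C)C)C(=O)C1 | starting material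
2 | propiolic acid (prop-2-ynoic acid) | C#CC(=O)O | starting material
3 | 2-[(4R)-4-methyl-2-oxocyclohexyl]propan-2-yl prop-2-ynoate (ring C1 epimerisable, not defined) | C[C@@H]1CCC(C(C)(C)OC(=O)C#C)C(=O)C1 | intermediate
4 | (6R,9R)-1,1,9-trimethyl-2-oxaspiro[5.5]undec-4-ene-3,7-dione | CC1(C)OC(=O)C=C[C@]12CC[C@@H](C)CC2=O | intermediate
5 | (6R,9R)-1,1,9-trimethyl-8-methylidene-2-oxaspiro[5.5]undec-4-ene-3,7-dione | CC1(C)OC(=O)C=C[C@]12CC[C@@H](C)C(=C)C2=O | intermediate
6 | (6R)-8-(bromomethyl)-1,1,9-trimethyl-2-oxaspiro[5.5]undeca-4,8-diene-3,7-dione | CC1(C)OC(=O)C=C[C@]12CCC(C)=C(CBr)C2=O | intermediate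
7 | 4-hydroxy-3,5-dimethylbenzoic acid | Cc1cc(cc(C)c1O)C(=O)O | starting material
8 | 5-hydroxy-4,6-dimethyl-2-benzofuran-1(3H)-one | O=C1OCc2c1cc(C)c(O)c2C | intermediate
9 | 7-bromo-5-hydroxy-4,6-dimethyl-2-benzofuran-1(3H)-one | O=C1OCc2c1c(Br)c(C)c(O)c2C | intermediate
10 | sodium 7-bromo-4,6-dimethyl-1-oxo-1,3-dihydro-2-benzofuran-5-olate | [Na+].[O-]c1c(C)c(Br)c2C(=O)OCc2c1C | intermediate
11 | (4R)-7-bromo-4,6-dimethyl-4-{[(6R)-1,1,9-trimethyl-3,7-dioxo-2-oxaspiro[5.5]undeca-4,8-dien-8-yl]methyl}-2-benzofuran-1,5(3H,4H)-dione (formed together with its 4S epimer) | CC1(C)OC(=O)C=C[C@]12CCC(C)=C(C[C@@]3(C)C(=O)C(C)=C(Br)C4=C3COC4=O)C2=O | intermediate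
12 | (4R)-7-bromo-4-{[(6R,8R)-1,1-dimethyl-9-methylidene-3,7-dioxo-2-oxaspiro[5.5]undec-4-en-8-yl]methyl}-4,6-dimethyl-2-benzofuran-1,5(3H,4H)-dione | CC1(C)OC(=O)C=C[C@]12CCC(=C)[C@@H](C[C@@]3(C)C(=O)C(C)=C(Br)C4=C3COC4=O)C2=O | intermediate
13 | cage bromo-enoate diketone: skeleton and cage configurations of 18, C10 ketone (no C10 methyl), C7′(Br)=C7a′ alkene | CC1(C)OC(=O)C=C[C@]12CC[C@]13C[C@]4(C)C(=O)[C@](C)(C[C@H]1C2=O)[C@]31COC(=O)C1=C4Br | intermediate
14 | cage enoate diketone: as 13 with H in place of Br at C7′ | CC1(C)OC(=O)C=C[C@]12CC[C@]13C[C@]4(C)C(=O)[C@](C)(C[C@H]1C2=O)[C@]31COC(=O)C1=C4 | intermediate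
15 | cage diene lactone: as 14 with C10=CH2 in place of the C10 ketone | CC1(C)OC(=O)C=C[C@]12CC[C@]13C[C@]4(C)C(=O)[C@](C)(C[C@H]1C2=C)[C@]31COC(=O)C1=C4 | intermediate
16 | C7′ pinacol boronate: as 17 with 4,4,5,5-tetramethyl-1,3,2-dioxaborolan-2-yl in place of the C7′ hydroxyl | CC1(C)OC(=O)C=C[C@]12CC[C@]13C[C@]4(C)C(=O)[C@](C)(C[C@H]1C2=C)[C@]31COC(=O)[C@H]1[C@H]4B1OC(C)(C)C(C)(C)O1 | intermediate
17 | 7′-hydroxy cage lactone: as 18 with C10=CH2 in place of C10(CH3)OH | CC1(C)OC(=O)C=C[C@]12CC[C@]13C[C@]4(C)C(=O)[C@](C)(C[C@H]1C2=C)[C@]31COC(=O)[C@H]1[C@H]4O | intermediate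
18 | CNP0360620.2 | CC1(C)OC(=O)C=C[C@]12CC[C@]13C[C@]4(C)C(=O)[C@](C)(C[C@H]1[C@@]2(C)O)[C@]31COC(=O)[C@H]1[C@H]4O | target

## Step count and risks

Total steps: 10. Longest linear sequence: 8 (steps 1, 2, 3, 6, 7, 8, 9, 10). Step 6 costs about half the material, because the unwanted C4′ epimer gives a separable diastereomeric cage.

Steps most likely to fail:

Step 1 (the proposed annulation). Propiolic acid may oligomerise, or ester 3 may revert faster than it cyclises. The known-chemistry fallback sets out from 1 and comes back at 4. The lithium dienolate of 1 (LDA, THF, −78 °C) is alkenylated at the α-carbon with tert-butyl (Z)-3-iodoacrylate (addition–elimination with retention, the electrophile entering axially, cis to the ring methyl) to give tert-butyl (2Z)-3-[(1R,4R)-4-methyl-2-oxo-1-(prop-1-en-2-yl)cyclohexyl]prop-2-enoate F1. CF3CO2H in CH2Cl2 then protonates the isopropenyl group and closes the δ-lactone through the ester oxygen with loss of 2-methylpropene, giving 4.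

Step 6 (one-pot alkylation, deconjugation and cycloaddition). Risks are O- instead of C-alkylation, base-induced retro-Michael fragmentation of the dienone, and a slow cycloaddition of the hindered matched isomer. The fallback sets out from 11 (made by the first half of step 6 and used crude) and comes back at 13; it takes the deconjugation out of enolate chemistry. TBSOTf and Et3N (CH2Cl2, −40 °C) convert 11 into the exocyclic silyl dienol ether of 11 (C10–OSi(tBu)Me2, C9=C10, C8=CH2) F2. Its 2-silyloxy-diene terminus is the dienophile in the intramolecular Diels–Alder reaction (toluene, 80 °C), giving the cage silyl enol ether (13 with C9=C10–OSi(tBu)Me2) F3. Bu4NF/AcOH then cleaves the silyl group and protonates C9 to the cis-fused ketone 13.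

Step 10 (Mukaiyama hydration). The face of oxygen capture at C10 is hard to predict, and the ring-A alkene may be reduced. The fallback sets out from 14 and comes back at 18; it makes the carbinol by C–C bond formation, which approaches C10 in the opposite sense to the radical route and so serves if step 10 gives the C10 epimer. MeMgBr/CeCl3 (THF, −78 °C) adds to the C10 ketone of 14 to give the tertiary alcohol enoate (18 lacking the C7′ hydroxyl, with C7′=C7a′) F4. Copper-catalysed borylation as in step 9 gives the C7′ pinacol boronate of 18 F5, and NaBO3·4H2O oxidises it to 18.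

Further compounds

F1 | step 1 | tert-butyl (2Z)-3-[(1R,4R)-4-methyl-2-oxo-1-(prop-1-en-2-yl)cyclohexyl]prop-2-enoate | CC(=C)[C@]1(/C=C\C(=O)OC(C)(C)C)CC[C@@H](C)CC1=O
F2 | step 6 | exocyclic silyl dienol ether of 11 (C10–OSi(tBu)Me2, C9=C10, C8=CH2) | CC1(C)OC(=O)C=C[C@]12CCC(=C)C(C[C@@]3(C)C(=O)C(C)=C(Br)C4=C3COC4=O)=C2O[Si](C)(C)C(C)(C)C
F3 | step 6 | cage silyl enol ether (13 with C9=C10–OSi(tBu)Me2) | CC1(C)OC(=O)C=C[C@]12CC[C@]13C[C@]4(C)C(=O)[C@](C)(CC1=C2O[Si](C)(C)C(C)(C)C)[C@]31COC(=O)C1=C4Br
F4 | step 10 | tertiary alcohol enoate (18 lacking the C7′ hydroxyl, with C7′=C7a′) | CC1(C)OC(=O)C=C[C@]12CC[C@]13C[C@]4(C)C(=O)[C@](C)(C[C@H]1[C@@]2(C)O)[C@]31COC(=O)C1=C4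
F5 | step 10 | C7′ pinacol boronate of 18 (boryl group in place of the C7′ hydroxyl) | CC1(C)OC(=O)C=C[C@]12CC[C@]13C[C@]4(C)C(=O)[C@](C)(C[C@H]1[C@@]2(C)O)[C@]31COC(=O)[C@H]1[C@H]4B1OC(C)(C)C(C)(C)O1
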